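(Readings and results come from a simulation on assumed constants; scatter was added.)

Take target out of the flask at 15 h, or leave target where it is: that is the choice, and two of us read the same runs differently.

| setting | eta | epsilon | flask |
|---|---|---|---|
| substrate | 0.050 M | 0.10 M | 0.050 M |
| coupling partner | 0.075 M | 0.075 M | 0.0750 M |
| temperature | 70 °C | 55 °C | 70 °C |
| remark | the very flask that is asked about, followed so far | run made earlier |  |
| time |  |  | 15 h |

| run | time / h | target / % | substrate / % |
|---|---|---|---|
| eta | 1.33 | 22.6 | 50.1 |
| eta | 2.50 | 26.6 | 32.0 |
| eta | 4.00 | 26.4 | 26.2 |
| eta | 5.00 | 25.8 | 23.5 |
| eta | 6.00 | 25.9 | 22.4 |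
| eta | 8.00 | 27.7 | 18.0 |
| eta | 10.0 | 27.6 | 18.6 |
| epsilon | 0.833 | 13.6 | 82.4 |
| epsilon | 2.00 | 21.6 | 70.1 |
| epsilon | 3.00 | 22.1 | 64.4 |
| epsilon | 4.00 | 22.3 | 58.3 |
| epsilon | 5.00 | 21.6 | 56.1 |
| epsilon | 6.00 | 21.2 | 52.9 |

(each reading ± 1 percentage point)
- teal: at 15 h take out 90% of the target then present, then wait 15 h
- amber: at 15 h raise the temperature by 10 K, then wait 15 h
- grey: change nothing and wait 15 h more
- green: at 15 h add coupling partner, 50.0% of the amount charged, then wait 15 h
- target that was removed still counts
- the earlier runs were read with a standard deviation of 1 percentage point
- additions bring no volume worth counting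
1. target, in percent of the substrate first charged, at 15 h
2. which option adds most target ("none" when 2 percentage points or less is all one gets) (teal / amber / grey / green / none)
3. target present, with what was taken out counted in, in percent of the substrate first charged, after teal
4. target present, with what was taken out counted in, in percent of the substrate first charged, after amber

In the eta run, which is this flask followed so far, target stands level from 2.50 h on while substrate goes on falling for some hours. One of us sees a coupling that has stopped working, so that nothing done to target can matter. I see a coupling that runs backward as fast as forward. The last two readings of the eta run give target 27.7% and substrate 18.3% of the charge, with coupling partner at 1.50 equivalents. If each lost substrate took one coupling partner and freed one released group, then target times lost substrate, over substrate left times coupling partner left, comes to 1.81; this is the stall quotient, the reaction quotient of the coupling. At 2.50 h the same count reads 0.689, so on my view the quotient climbed until forward and backward met.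

By the same readings target holds 33.8%, about a third, of the lost substrate, and I assume that this share stays for whatever remains in the flask. Taking out 90% of target removes 24.9% of the charge, and solving the quotient afresh puts lost substrate at 85.2%. My figure after teal is therefore 45.3% with the removed part counted, a gain of 18 percentage points, whereas the same reckoning for green puts lost substrate at 89.1% and its gain at 2.5 points.

The forecast takes the other side, “The productive channel has died”, and gives 26.8% at 15 h, 26.9% after teal, 27.1% after amber, and as best option none; on teal it parts from my figure.

The flask gives 27.4% at 15 h, 44.6% after teal and 25.4% after amber, so the best option is teal, adding 17 points, while green adds 2.3 points. The forecast's call stands for waiting and heating, where grey brings −0.27 points and amber −1.9 points, each less than the 2 points margin.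

    substrate + coupling partner ⇌ target + released group (K = 1.60, k = 0.150 M⁻¹ min⁻¹, Ea = 60.0 kJ mol⁻¹, ΔH = 37.0 kJ mol⁻¹)
    target ⇌ isomer of the product (K = 1.90, k = 0.0260 min⁻¹, Ea = 97.0 kJ mol⁻¹, ΔH = 15.0 kJ mol⁻¹)
    target → over-reaction product (k = 3.80 × 10⁻⁵ min⁻¹, Ea = 121 kJ mol⁻¹)
    (constants at 70 °C)

Counted from the state of this flask at 15.0 h, the quotient is 1.59. The neighbour flask has 0.045 M of coupling partner, 0.900 equivalents, which makes coupling partner the limiting reagent. Carrying 1.81 and the target share over, lost substrate comes to 66.0%, which leaves substrate at 34.0% and target at 22.3%. At 15 h the neighbour flask holds substrate 35.4% and target 22.0%.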